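Time separates south-east, stopped after 6.0 min, from east, stopped after 20 min; the charges of the two closed flasks are equal, and two chemists dispute what the extra time buys.

| setting | Sunday's | south-east | east |
|---|---|---|---|
| free monomer | 1.5 M | 3.0 M | 3.0 M |
| protic impurity | 0.60 M | 0.600 M | 0.600 M |
| initiator | 150 mM | 150 mM | 150 mM |
| remark | run made earlier |  |  |
| time |  | 6.0 min | 20 min |

- Sunday's (time / min: monomer in chains / %, free monomer / %): 0.833: 22, 44; 2.50: 44, 16; 5.00: 56, 5; 8.00: 60, 0

(standard deviation of a reading: 1.5 percentage points)

- the average divides the monomer in chains by the number of chains begun, living and dead together
- the earlier runs do not show the number of chains; that part of a forecast is a guess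

1. which of the two ends with the longer chains by the average number of monomer units in a chain (chains begun, living or dead) ("neither" if they lie within 10 %) (south-east / east / neither)
2. average number of monomer units in a chain (chains begun, living or dead) at the end, south-east
3. average number of monomer units in a chain (chains begun, living or dead) at the end, east

Both start from Sunday's run. There, chains plus free monomer level off at 60 % of the charge, so 0.600 M of free monomer went elsewhere, close to the protic impurity charged, 0.60 M.

Vera reckons by the charge. She takes ([free monomer] − [protic impurity])/[initiator] at the start, which gives 16.0, and calls this the book length: the monomer units per chain once the impurity has had its share, with one chain per initiator. The runs do not show that chain count.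

Marc reckons by the clock. Between 0.833 min and 2.50 min, Sunday's chains took up monomer at 0.198 M min⁻¹. If that pace held steady, south-east would stand at 7.92 units. The book length would be reached at 12.1 min, which is later than south-east's stop and earlier than east's, so east would win.

Vera answers that Sunday's free monomer did not fall steadily. It went from 16 % to 5 % between 2.50 min and 5.00 min, which reads as a pseudo-first-order constant of 0.465 min⁻¹ and a half-life of 1.49 min. South-east's run then holds 4.03 half-lives, leaving about 6.14 % of the free monomer, inside the margin of 10 %.

The forecast is hers: south-east 15, east 16, longer: neither. On the count it says: “I guess one chain per initiator”.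

The flask gives 15.2 for south-east and 15.4 for east, so the answer is neither.

    free monomer + initiator → living end + monomer in chains (k = 0.0260 M⁻¹ s⁻¹)
    free monomer + living end → monomer in chains + living end, rate k2*[living end]*[free monomer] (k = 0.0670 M⁻¹ s⁻¹)
    living end + monomer in chains → dead end (k = 3.40 × 10⁻⁴ M⁻¹ s⁻¹)
    protic impurity + free monomer → quenched substrate (k = 0.0330 M⁻¹ s⁻¹)

Marc's clock has the early run: at 0.600 min, south-east stood at 4.67. The book length parts from the flask in a neighbour, east with 0.75 M of free monomer: there it comes to 1.00, and the flask gives 2.68. South-east and east are not quite at rest. Left until 60.0 min, south-east reads 15.1. East, left until 200 min, reads 15.0, with its living end down from 0.0629 M to 1.58 × 10⁻⁵ M.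

(All runs are simulated with made-up constants, and the scatter is random.)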